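**Strategy**

The route rests on disconnecting the ring-fusion bond C3a–C7a (indane numbering) shared by the cyclopentane (ring B) and the cyclohexane (ring A). One intramolecular Diels–Alder reaction forms this bond together with C4–C5, closing both carbocycles and setting C3a, C4 and C7a. Its precursor is an acyclic enone in which the C1 oxygen is tied to the future methylene carbon on C7 as a temporary 2,5-dihydrofuran bearing the diene, made in the same flask by enyne metathesis. The step exploits the cis relation of O–C1 (ring B) and C7 (ring A); the extra ring is later opened and a selenoxide [2,3]-shift unveils the exocyclic methylene and the C6 oxygen.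

Key step: step 14

Assumption: the 2-methylbutanoate is (R) as encoded; 8, 13, 28, 34, phenyl trimethylsilyl selenide and prop-2-yn-1-yl 2,2,2-trichloroacetimidate are taken as purchasable.

**Route**

Step 1
Reactants: 1 (R)-4-benzyloxazolidin-2-one; 2 (E)-but-2-enoyl chloride
Product: 3 (R)-4-benzyl-3-[(E)-but-2-enoyl]oxazolidin-2-one
Conditions: n-BuLi, THF, −78 °C; then 2, −78 → 0 °C
Reagents that add atoms: none
Why: N-acylation of the lithiated oxazolidinone by the acid chloride (imide formation) should proceed without touching the auxiliary stereocenter.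

Step 2
Reactants: 3 (R)-4-benzyl-3-[(E)-but-2-enoyl]oxazolidin-2-one; 4 acetaldehyde
Product: 7 (R)-4-benzyl-3-[(2R,3S)-2-ethenyl-3-hydroxybutanoyl]oxazolidin-2-one, via boron dienolate 5 (not isolated), via boron aldolate 6 (not isolated)
Conditions: Bu2BOTf, Et3N, CH2Cl2, −78 → 0 °C; 4, −78 → 0 °C; then H2O2, MeOH, pH 7 buffer
Reagents that add atoms: none
Why: Evans syn-aldol reaction, in which the Z-configured boron dienolate reacts at its α-carbon through a Zimmerman–Traxler chair whose face is fixed by the (R)-benzyl auxiliary, should set the later C3 (2R here) and its carbinol carbon (S).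

Step 3
Reactants: 7 (R)-4-benzyl-3-[(2R,3S)-2-ethenyl-3-hydroxybutanoyl]oxazolidin-2-one; 8 (S)-but-3-en-2-ol
Product: 9 (R)-4-benzyl-3-{(2R,3E,5S)-5-hydroxy-2-[(1S)-1-hydroxyethyl]hex-3-enoyl}oxazolidin-2-one
Conditions: second-generation Hoveyda–Grubbs catalyst (5 mol %), 8 (4 equiv), 1,4-benzoquinone (10 mol %), CH2Cl2, 40 °C
Reagents that add atoms: none
Why: Olefin cross-metathesis of the only terminal alkene with an excess of a reactive allylic alcohol should give the E-alkene, a masked enone that survives the hydride and organoboron steps.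

Step 4
Reactants: 9 (R)-4-benzyl-3-{(2R,3E,5S)-5-hydroxy-2-[(1S)-1-hydroxyethyl]hex-3-enoyl}oxazolidin-2-one
Product: 10 (R)-4-benzyl-3-{(2R,3E,5S)-5-[(tert-butyldimethylsilyl)oxy]-2-[(1S)-1-[(tert-butyldimethylsilyl)oxy]ethyl]hex-3-enoyl}oxazolidin-2-one
Conditions: TBSOTf (2.5 equiv), 2,6-lutidine, CH2Cl2, 0 °C
Reagents that add atoms: tert-butyldimethylsilyl trifluoromethanesulfonate, CC(C)(C)[Si](C)(C)OS(=O)(=O)C(F)(F)F
Why: Silylation of both secondary alcohols with the silyl triflate and a hindered base should leave all stereocenters untouched.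

Step 5
Reactants: 10 (R)-4-benzyl-3-{(2R,3E,5S)-5-[(tert-butyldimethylsilyl)oxy]-2-[(1S)-1-[(tert-butyldimethylsilyl)oxy]ethyl]hex-3-enoyl}oxazolidin-2-one
Product: 11 (2S,3E,5S)-5-[(tert-butyldimethylsilyl)oxy]-2-[(1S)-1-[(tert-butyldimethylsilyl)oxy]ethyl]hex-3-en-1-ol
Conditions: LiBH4, MeOH (1 equiv), THF, 0 °C
Reagents that add atoms: none
Why: Reductive cleavage of the imide by hydride attack at the exocyclic carbonyl should give the primary alcohol and return the auxiliary.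

Step 6
Reactants: 11 (2S,3E,5S)-5-[(tert-butyldimethylsilyl)oxy]-2-[(1S)-1-[(tert-butyldimethylsilyl)oxy]ethyl]hex-3-en-1-ol
Product: 12 (2R,3E,5S)-5-[(tert-butyldimethylsilyl)oxy]-2-[(1S)-1-[(tert-butyldimethylsilyl)oxy]ethyl]hex-3-enal
Conditions: Dess–Martin periodinane, NaHCO3, CH2Cl2, 0 °C → rt; used crude
Reagents that add atoms: none
Why: Dess–Martin oxidation under buffered, non-basic conditions should give the α-branched β,γ-unsaturated aldehyde without epimerisation or migration of the alkene.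

Step 7
Reactants: 12 (2R,3E,5S)-5-[(tert-butyldimethylsilyl)oxy]-2-[(1S)-1-[(tert-butyldimethylsilyl)oxy]ethyl]hex-3-enal; 13 3-(methoxymethoxy)prop-1-ene
Product: 16 (3R,4R,5S,6E,8S)-8-[(tert-butyldimethylsilyl)oxy]-5-[(1S)-1-[(tert-butyldimethylsilyl)oxy]ethyl]-3-(methoxymethoxy)nona-1,6-dien-4-ol, via allylborane 14 (not isolated), via borinate ester 15 (not isolated)
Conditions: 13, s-BuLi, THF, −78 °C; (−)-B-methoxydiisopinocampheylborane [(−)-Ipc2BOMe, from (+)-α-pinene]; BF3·OEt2; then 12, −78 °C; NaOH, H2O2, 0 °C → rt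
Reagents that add atoms: none
Why: Brown alkoxyallylboration, in which the (Z)-γ-alkoxyallylborane adds through a chair transition state so that the Z geometry sets the syn relation of the two oxygens and the isopinocampheyl groups direct attack to the Si face of the aldehyde, should set C4 (R) and C3 (R) under reagent control.

Step 8
Reactants: 16 (3R,4R,5S,6E,8S)-8-[(tert-butyldimethylsilyl)oxy]-5-[(1S)-1-[(tert-butyldimethylsilyl)oxy]ethyl]-3-(methoxymethoxy)nona-1,6-dien-4-ol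
Product: 17 (3R,4R,5S,6E,8S)-8-[(tert-butyldimethylsilyl)oxy]-5-[(1S)-1-[(tert-butyldimethylsilyl)oxy]ethyl]-3-(methoxymethoxy)nona-1,6-dien-4-yl 2-methylpropanoate
Conditions: isobutyryl chloride, pyridine, DMAP (cat.), CH2Cl2, 0 → 40 °C
Reagents that add atoms: 2-methylpropanoyl chloride, CC(C)C(Cl)=O
Why: DMAP-catalysed acylation of the hindered secondary alcohol should install the isobutyrate of the target with retention.

Step 9
Reactants: 17 (3R,4R,5S,6E,8S)-8-[(tert-butyldimethylsilyl)oxy]-5-[(1S)-1-[(tert-butyldimethylsilyl)oxy]ethyl]-3-(methoxymethoxy)nona-1,6-dien-4-yl 2-methylpropanoate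
Product: 18 (3R,4R,5R,6E,8S)-8-hydroxy-5-[(1S)-1-hydroxyethyl]-3-(methoxymethoxy)nona-1,6-dien-4-yl 2-methylpropanoate
Conditions: HF·pyridine, pyridine, THF, 0 °C → rt
Reagents that add atoms: none
Why: Fluoride-mediated cleavage of both silyl ethers under buffered acidic conditions should leave the acetal, the ester and the alkenes intact and avoid acyl migration.

Step 10
Reactants: 18 (3R,4R,5R,6E,8S)-8-hydroxy-5-[(1S)-1-hydroxyethyl]-3-(methoxymethoxy)nona-1,6-dien-4-yl 2-methylpropanoate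
Product: 19 (3R,4R,5R,6E)-5-[(1S)-1-hydroxyethyl]-3-(methoxymethoxy)-8-oxonona-1,6-dien-4-yl 2-methylpropanoate
Conditions: MnO2 (excess), CH2Cl2, rt
Reagents that add atoms: none
Why: MnO2 oxidises only the allylic alcohol (chemoselective allylic oxidation), which should give the E-enone and remove the auxiliary stereocenter brought in by 8.

Step 11
Reactants: 19 (3R,4R,5R,6E)-5-[(1S)-1-hydroxyethyl]-3-(methoxymethoxy)-8-oxonona-1,6-dien-4-yl 2-methylpropanoate
Product: 20 (3R,4R,5R,6E)-5-[(1S)-1-acetoxyethyl]-3-(methoxymethoxy)-8-oxonona-1,6-dien-4-yl 2-methylpropanoate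
Conditions: Ac2O, pyridine, DMAP (cat.), CH2Cl2, 0 °C
Reagents that add atoms: acetic anhydride, CC(=O)OC(C)=O
Why: Acetylation of the remaining secondary alcohol should install the side-chain acetate of the target faster than any 1,3-acyl migration.

Step 12
Reactants: 20 (3R,4R,5R,6E)-5-[(1S)-1-acetoxyethyl]-3-(methoxymethoxy)-8-oxonona-1,6-dien-4-yl 2-methylpropanoate
Product: 22 (3R,4R,5R,6E)-5-[(1S)-1-acetoxyethyl]-3-hydroxy-8-oxonona-1,6-dien-4-yl 2-methylpropanoate, via dimethylborinate 21 (not isolated)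
Conditions: Me2BBr, CH2Cl2, −78 °C; then aq. NaHCO3, THF
Reagents that add atoms: none
Why: Lewis-acid cleavage of the methoxymethyl acetal by the bromoborane at low temperature should free the C3 hydroxyl while esters and enone stay intact.

Step 13
Reactants: 22 (3R,4R,5R,6E)-5-[(1S)-1-acetoxyethyl]-3-hydroxy-8-oxonona-1,6-dien-4-yl 2-methylpropanoate
Product: 23 (3R,4R,5R,6E)-5-[(1S)-1-acetoxyethyl]-8-oxo-3-(prop-2-yn-1-yloxy)nona-1,6-dien-4-yl 2-methylpropanoate
Conditions: prop-2-yn-1-yl 2,2,2-trichloroacetimidate, TfOH (5 mol %), CH2Cl2/cyclohexane, 0 °C → rt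
Reagents that add atoms: prop-2-yn-1-yl 2,2,2-trichloroacetimidate, C#CCOC(=N)C(Cl)(Cl)Cl
Why: Acid-catalysed O-alkylation with the trichloroacetimidate avoids an alkoxide and hence acyl migration from the neighbouring isobutyrate.

Step 14
Reactants: 23 (3R,4R,5R,6E)-5-[(1S)-1-acetoxyethyl]-8-oxo-3-(prop-2-yn-1-yloxy)nona-1,6-dien-4-yl 2-methylpropanoate
Product: 25 (1R,2R,3R,3aR,4S,7aS)-4-acetyl-3-[(1S)-1-acetoxyethyl]-2,3,3a,4,5,7a-hexahydro-1H-1,7-(epoxymethano)inden-2-yl 2-methylpropanoate, via dienyl dihydrofuran 24 (not isolated)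
Conditions: second-generation Grubbs catalyst (5 mol %), ethylene (1 atm), toluene, 60 °C; then argon purge, BHT, 130 °C (sealed tube)
Reagents that add atoms: none
Why: The ruthenium alkylidene loads on the vinyl group, closes the dihydrofuran by exo enyne ring-closing metathesis through a ruthenacyclobutene and releases the vinylcarbene as the 1,3-diene 24; on heating, 24 undergoes a concerted [4+2] cycloaddition (type 1 intramolecular Diels–Alder reaction of a 1,3,8-nonatriene), the closest known reaction type being the tandem enyne metathesis–intramolecular Diels–Alder sequence. Ring B closes by the C3a–C7a bond in the fused mode enforced by the three-atom tether, ring A closes by the C4–C5 bond, and the dihydrofuran closes by 5-exo metathesis. C7a is controlled by C1: the ring oxygen is held in the diene plane, so the enone can only reach the face that carries the C2 chain, which places O–C1 cis to C7. C3a and C4 are controlled by the E geometry of the enone (H3a and H4 trans) and by the endo transition state in which the C3 hydrogen eclipses the enone (allylic 1,3-strain keeps the 1-acetoxyethyl group outside), which should give the trans ring fusion. The step needs endo over exo selectivity and fused over bridged regiochemistry; the first rests on secondary orbital overlap and the C3 substituent, the second on the tether length.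

Step 15
Reactants: 25 (1R,2R,3R,3aR,4S,7aS)-4-acetyl-3-[(1S)-1-acetoxyethyl]-2,3,3a,4,5,7a-hexahydro-1H-1,7-(epoxymethano)inden-2-yl 2-methylpropanoate
Product: 27 (1R,2R,3R,3aR,4S,7aS)-4-acetyl-3-[(1S)-1-acetoxyethyl]-1-hydroxy-7-[(phenylselanyl)methyl]-2,3,3a,4,5,7a-hexahydro-1H-inden-2-yl 2-methylpropanoate, via trimethylsilyl ether 26 (not isolated)
Conditions: PhSeSiMe3, ZnI2 (10 mol %), toluene, 0 °C → rt; then citric acid, MeOH/H2O
Reagents that add atoms: phenyl trimethylsilyl selenide, C[Si](C)(C)[Se]c1ccccc1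
Why: Silyl selenide cleavage of an ether, in which ZnI2-assisted silylation of the ring oxygen is followed by SN2 attack of selenide at the primary allylic carbon, should open the temporary ring and give the C1 alcohol after hydrolysis of the silyl ether.

Step 16
Reactants: 27 (1R,2R,3R,3aR,4S,7aS)-4-acetyl-3-[(1S)-1-acetoxyethyl]-1-hydroxy-7-[(phenylselanyl)methyl]-2,3,3a,4,5,7a-hexahydro-1H-inden-2-yl 2-methylpropanoate; 28 (R)-2-methylbutanoic acid
Product: 29 (1R,2R,3R,3aR,4S,7aS)-4-acetyl-3-[(1S)-1-acetoxyethyl]-2-(2-methylpropanoyloxy)-7-[(phenylselanyl)methyl]-2,3,3a,4,5,7a-hexahydro-1H-inden-1-yl (2R)-2-methylbutanoate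
Conditions: EDC·HCl, DMAP, CH2Cl2, 0 °C → rt
Reagents that add atoms: none
Why: Carbodiimide (Steglich-type) esterification should acylate the C1 hydroxyl with retention, the trans-disposed C2 ester being poorly placed to migrate.

Step 17
Reactants: 29 (1R,2R,3R,3aR,4S,7aS)-4-acetyl-3-[(1S)-1-acetoxyethyl]-2-(2-methylpropanoyloxy)-7-[(phenylselanyl)methyl]-2,3,3a,4,5,7a-hexahydro-1H-inden-1-yl (2R)-2-methylbutanoate
Product: 30 (1R,2R,3R,3aR,4S,7aS)-3-[(1S)-1-acetoxyethyl]-4-[(2R)-2-methyloxiran-2-yl]-2-(2-methylpropanoyloxy)-7-[(phenylselanyl)methyl]-2,3,3a,4,5,7a-hexahydro-1H-inden-1-yl (2R)-2-methylbutanoate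
Conditions: Me3S(O)I, NaH, THF (ylide preformed); then 29, LaLi3[(R)-BINOLate]3 (5 mol %), tris(2,4,6-trimethoxyphenyl)phosphine oxide (5 mol %), 5 Å MS, THF, rt
Reagents that add atoms: trimethylsulfoxonium iodide, C[S+](C)(C)=O.[I-]
Why: Catalytic asymmetric Corey–Chaykovsky epoxidation of a methyl ketone, in which the chiral lanthanum–lithium binaphthoxide binds ketone and ylide, should deliver the methylene to one carbonyl face and set the oxirane carbon (R) under catalyst control (the antipodal catalyst is used if the sense is opposite).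

Step 18
Reactants: 30 (1R,2R,3R,3aR,4S,7aS)-3-[(1S)-1-acetoxyethyl]-4-[(2R)-2-methyloxiran-2-yl]-2-(2-methylpropanoyloxy)-7-[(phenylselanyl)methyl]-2,3,3a,4,5,7a-hexahydro-1H-inden-1-yl (2R)-2-methylbutanoate
Product: 33 (1R,2R,3R,3aR,4S,6S,7aS)-3-[(1S)-1-acetoxyethyl]-6-hydroxy-7-methylidene-4-[(2R)-2-methyloxiran-2-yl]-2-(2-methylpropanoyloxy)octahydro-1H-inden-1-yl (2R)-2-methylbutanoate, via selenoxide 31 (not isolated), via selenenate ester 32 (not isolated)
Conditions: H2O2 (30 % aq.), pyridine, CH2Cl2, 0 °C → rt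
Reagents that add atoms: hydrogen peroxide, OO
Why: Selenide oxidation and [2,3]-sigmatropic selenoxide–selenenate rearrangement (Mislow–Evans type) move oxygen to C6 and create the exocyclic methylene, and delivery to the face anti to the C1 acyloxy group along the axial trajectory should set C6 (S).

Step 19
Reactants: 34 (S)-but-3-yn-2-ol
Product: 36 (2E,4S)-4-hydroxy-3-methylpent-2-enoic acid, via alkenylalane 35 (not isolated)
Conditions: AlMe3 (3 equiv), Cp2ZrCl2 (0.25 equiv), CH2Cl2, 0 °C → rt; then n-BuLi, THF, −78 °C; CO2, −78 → 0 °C; aq. HCl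
Reagents that add atoms: trimethylaluminium, C[Al](C)C; carbon dioxide, O=C=O
Why: Negishi zirconium-catalysed carboalumination adds methyl and aluminium syn with aluminium at the terminal carbon, and carboxylation of the derived alanate with retention should give the E-acid with the carbinol center untouched.

Step 20
Reactants: 36 (2E,4S)-4-hydroxy-3-methylpent-2-enoic acid
Product: 38 (2E,4S)-4-acetoxy-3-methylpent-2-enoic acid, via mixed acetic anhydride 37 (not isolated)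
Conditions: Ac2O, pyridine, DMAP (cat.), CH2Cl2, 0 °C → rt; then H2O, NaHCO3; acidify
Reagents that add atoms: acetic anhydride, CC(=O)OC(C)=O
Why: Acetylation of the secondary alcohol is accompanied by mixed-anhydride formation at the acid, which aqueous work-up should hydrolyse back to the free acid.

Step 21
Reactants: 33 (1R,2R,3R,3aR,4S,6S,7aS)-3-[(1S)-1-acetoxyethyl]-6-hydroxy-7-methylidene-4-[(2R)-2-methyloxiran-2-yl]-2-(2-methylpropanoyloxy)octahydro-1H-inden-1-yl (2R)-2-methylbutanoate; 38 (2E,4S)-4-acetoxy-3-methylpent-2-enoic acid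
Product: 40 (1R,2R,3R,3aR,4S,6S,7aS)-3-[(1S)-1-acetoxyethyl]-6-{[(2E,4S)-4-acetoxy-3-methylpent-2-enoyl]oxy}-7-methylidene-4-[(2R)-2-methyloxiran-2-yl]-2-(2-methylpropanoyloxy)octahydro-1H-inden-1-yl (2R)-2-methylbutanoate, via mixed trichlorobenzoic anhydride 39 (not isolated)
Conditions: 38, 2,4,6-trichlorobenzoyl chloride, Et3N, toluene, rt; then 33, DMAP, toluene, rt
Reagents that add atoms: none
Why: Yamaguchi esterification through the mixed anhydride should acylate the hindered axial allylic alcohol with retention at C6 and without disturbing the epoxide.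

**Compound list**

1 | (R)-4-benzyloxazolidin-2-one | O=C1OC[C@@H](Cc2ccccc2)N1 | starting material
2 | (E)-but-2-enoyl chloride | C/C=C/C(Cl)=O | starting material
3 | (R)-4-benzyl-3-[(E)-but-2-enoyl]oxazolidin-2-one | C/C=C/C(=O)N1[C@H](Cc2ccccc2)COC1=O | intermediate
4 | acetaldehyde | CC=O | starting material
5 | (Z)-O-dibutylboryl dienolate of 3 (enolate oxygen cis to the vinyl group) | C=C/C=C(\OB(CCCC)CCCC)N1[C@H](Cc2ccccc2)COC1=O | intermediate
6 | O-dibutylboryl aldolate of 7 | C=C[C@H]([C@H](C)OB(CCCC)CCCC)C(=O)N1[C@H](Cc2ccccc2)COC1=O | intermediate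
7 | (R)-4-benzyl-3-[(2R,3S)-2-ethenyl-3-hydroxybutanoyl]oxazolidin-2-one | C=C[C@H]([C@H](C)O)C(=O)N1[C@H](Cc2ccccc2)COC1=O | intermediate
8 | (S)-but-3-en-2-ol | C=C[C@H](C)O | starting material
9 | (R)-4-benzyl-3-{(2R,3E,5S)-5-hydroxy-2-[(1S)-1-hydroxyethyl]hex-3-enoyl}oxazolidin-2-one | C[C@H](O)/C=C/[C@H]([C@H](C)O)C(=O)N1[C@H](Cc2ccccc2)COC1=O | intermediate
10 | (R)-4-benzyl-3-{(2R,3E,5S)-5-[(tert-butyldimethylsilyl)oxy]-2-[(1S)-1-[(tert-butyldimethylsilyl)oxy]ethyl]hex-3-enoyl}oxazolidin-2-one | C[C@H](O[Si](C)(C)C(C)(C)C)/C=C/[C@H]([C@H](C)O[Si](C)(C)C(C)(C)C)C(=O)N1[C@H](Cc2ccccc2)COC1=O | intermediate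
11 | (2S,3E,5S)-5-[(tert-butyldimethylsilyl)oxy]-2-[(1S)-1-[(tert-butyldimethylsilyl)oxy]ethyl]hex-3-en-1-ol | C[C@H](O[Si](C)(C)C(C)(C)C)/C=C/[C@H]([C@H](C)O[Si](C)(C)C(C)(C)C)CO | intermediate
12 | (2R,3E,5S)-5-[(tert-butyldimethylsilyl)oxy]-2-[(1S)-1-[(tert-butyldimethylsilyl)oxy]ethyl]hex-3-enal | C[C@H](O[Si](C)(C)C(C)(C)C)/C=C/[C@H]([C@H](C)O[Si](C)(C)C(C)(C)C)C=O | intermediate
13 | 3-(methoxymethoxy)prop-1-ene (allyl methoxymethyl ether) | C=CCOCOC | starting material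
14 | [(Z)-3-(methoxymethoxy)prop-2-en-1-yl]diisopinocampheylborane (isopinocampheyl groups from (+)-α-pinene) | COCO/C=C\CB([C@@H]1C[C@@H]2C[C@H]([C@H]1C)C2(C)C)[C@@H]1C[C@@H]2C[C@H]([C@H]1C)C2(C)C | intermediate
15 | O-diisopinocampheylboryl derivative (borinate) of 16 at the C4 oxygen | C=C[C@@H](OCOC)[C@H](OB([C@@H]1C[C@@H]2C[C@H]([C@H]1C)C2(C)C)[C@@H]1C[C@@H]2C[C@H]([C@H]1C)C2(C)C)[C@@H]([C@H](C)O[Si](C)(C)C(C)(C)C)/C=C/[C@H](C)O[Si](C)(C)C(C)(C)C | intermediate
16 | (3R,4R,5S,6E,8S)-8-[(tert-butyldimethylsilyl)oxy]-5-[(1S)-1-[(tert-butyldimethylsilyl)oxy]ethyl]-3-(methoxymethoxy)nona-1,6-dien-4-ol | C=C[C@@H](OCOC)[C@H](O)[C@@H]([C@H](C)O[Si](C)(C)C(C)(C)C)/C=C/[C@H](C)O[Si](C)(C)C(C)(C)C | intermediate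
17 | (3R,4R,5S,6E,8S)-8-[(tert-butyldimethylsilyl)oxy]-5-[(1S)-1-[(tert-butyldimethylsilyl)oxy]ethyl]-3-(methoxymethoxy)nona-1,6-dien-4-yl 2-methylpropanoate | C=C[C@@H](OCOC)[C@H](OC(=O)C(C)C)[C@@H]([C@H](C)O[Si](C)(C)C(C)(C)C)/C=C/[C@H](C)O[Si](C)(C)C(C)(C)C | intermediate
18 | (3R,4R,5R,6E,8S)-8-hydroxy-5-[(1S)-1-hydroxyethyl]-3-(methoxymethoxy)nona-1,6-dien-4-yl 2-methylpropanoate | C=C[C@@H](OCOC)[C@H](OC(=O)C(C)C)[C@@H]([C@H](C)O)/C=C/[C@H](C)O | intermediate
19 | (3R,4R,5R,6E)-5-[(1S)-1-hydroxyethyl]-3-(methoxymethoxy)-8-oxonona-1,6-dien-4-yl 2-methylpropanoate | C=C[C@@H](OCOC)[C@H](OC(=O)C(C)C)[C@@H]([C@H](C)O)/C=C/C(C)=O | intermediate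
20 | (3R,4R,5R,6E)-5-[(1S)-1-acetoxyethyl]-3-(methoxymethoxy)-8-oxonona-1,6-dien-4-yl 2-methylpropanoate | C=C[C@@H](OCOC)[C@H](OC(=O)C(C)C)[C@@H]([C@H](C)OC(C)=O)/C=C/C(C)=O | intermediate
21 | O-dimethylboryl derivative (dimethylborinate) of 22 at the C3 oxygen | C=C[C@@H](OB(C)C)[C@H](OC(=O)C(C)C)[C@@H]([C@H](C)OC(C)=O)/C=C/C(C)=O | intermediate
22 | (3R,4R,5R,6E)-5-[(1S)-1-acetoxyethyl]-3-hydroxy-8-oxonona-1,6-dien-4-yl 2-methylpropanoate | C=C[C@@H](O)[C@H](OC(=O)C(C)C)[C@@H]([C@H](C)OC(C)=O)/C=C/C(C)=O | intermediate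
23 | (3R,4R,5R,6E)-5-[(1S)-1-acetoxyethyl]-8-oxo-3-(prop-2-yn-1-yloxy)nona-1,6-dien-4-yl 2-methylpropanoate | C=C[C@@H](OCC#C)[C@H](OC(=O)C(C)C)[C@@H]([C@H](C)OC(C)=O)/C=C/C(C)=O | intermediate
24 | (1R,2R,3E)-2-[(1S)-1-acetoxyethyl]-1-[(2R)-4-ethenyl-2,5-dihydrofuran-2-yl]-5-oxohex-3-en-1-yl 2-methylpropanoate | C=CC1=C[C@H]([C@H](OC(=O)C(C)C)[C@@H]([C@H](C)OC(C)=O)/C=C/C(C)=O)OC1 | intermediate
25 | (1R,2R,3R,3aR,4S,7aS)-4-acetyl-3-[(1S)-1-acetoxyethyl]-2,3,3a,4,5,7a-hexahydro-1H-1,7-(epoxymethano)inden-2-yl 2-methylpropanoate (O on C1, CH2 on C7, H3a and H7a trans) | CC(=O)[C@H]1CC=C2CO[C@H]3[C@H](OC(=O)C(C)C)[C@@H]([C@H](C)OC(C)=O)[C@H]1[C@@H]23 | intermediate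
26 | C1 O-trimethylsilyl ether of 27 | CC(=O)[C@H]1CC=C(C[Se]c3ccccc3)[C@H]2[C@@H](O[Si](C)(C)C)[C@H](OC(=O)C(C)C)[C@@H]([C@H](C)OC(C)=O)[C@H]12 | intermediate
27 | (1R,2R,3R,3aR,4S,7aS)-4-acetyl-3-[(1S)-1-acetoxyethyl]-1-hydroxy-7-[(phenylselanyl)methyl]-2,3,3a,4,5,7a-hexahydro-1H-inden-2-yl 2-methylpropanoate | CC(=O)[C@H]1CC=C(C[Se]c3ccccc3)[C@H]2[C@@H](O)[C@H](OC(=O)C(C)C)[C@@H]([C@H](C)OC(C)=O)[C@H]12 | intermediate
28 | (R)-2-methylbutanoic acid | CC[C@@H](C)C(=O)O | starting material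
29 | (1R,2R,3R,3aR,4S,7aS)-4-acetyl-3-[(1S)-1-acetoxyethyl]-2-(2-methylpropanoyloxy)-7-[(phenylselanyl)methyl]-2,3,3a,4,5,7a-hexahydro-1H-inden-1-yl (2R)-2-methylbutanoate | CC(=O)[C@H]1CC=C(C[Se]c3ccccc3)[C@H]2[C@@H](OC(=O)[C@H](C)CC)[C@H](OC(=O)C(C)C)[C@@H]([C@H](C)OC(C)=O)[C@H]12 | intermediate
30 | (1R,2R,3R,3aR,4S,7aS)-3-[(1S)-1-acetoxyethyl]-4-[(2R)-2-methyloxiran-2-yl]-2-(2-methylpropanoyloxy)-7-[(phenylselanyl)methyl]-2,3,3a,4,5,7a-hexahydro-1H-inden-1-yl (2R)-2-methylbutanoate | C[C@]4(CO4)[C@H]1CC=C(C[Se]c3ccccc3)[C@H]2[C@@H](OC(=O)[C@H](C)CC)[C@H](OC(=O)C(C)C)[C@@H]([C@H](C)OC(C)=O)[C@H]12 | intermediate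
31 | Se-oxide (selenoxide) of 30 | C[C@]4(CO4)[C@H]1CC=C(C[Se](=O)c3ccccc3)[C@H]2[C@@H](OC(=O)[C@H](C)CC)[C@H](OC(=O)C(C)C)[C@@H]([C@H](C)OC(C)=O)[C@H]12 | intermediate
32 | C6 O-phenylselanyl derivative (benzeneselenenate) of 33 | C=C1[C@H]2[C@@H](OC(=O)[C@H](C)CC)[C@H](OC(=O)C(C)C)[C@@H]([C@H](C)OC(C)=O)[C@@H]2[C@@H]([C@]2(C)CO2)C[C@@H]1O[Se]c3ccccc3 | intermediate
33 | (1R,2R,3R,3aR,4S,6S,7aS)-3-[(1S)-1-acetoxyethyl]-6-hydroxy-7-methylidene-4-[(2R)-2-methyloxiran-2-yl]-2-(2-methylpropanoyloxy)octahydro-1H-inden-1-yl (2R)-2-methylbutanoate | C=C1[C@H]2[C@@H](OC(=O)[C@H](C)CC)[C@H](OC(=O)C(C)C)[C@@H]([C@H](C)OC(C)=O)[C@@H]2[C@@H]([C@]2(C)CO2)C[C@@H]1O | intermediate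
34 | (S)-but-3-yn-2-ol | C#C[C@H](C)O | starting material
35 | (E)-alkenylalane: O-dimethylaluminio (S)-4-(dimethylaluminio)-3-methylbut-3-en-2-olate (Al trans to the carbinol carbon) | C[C@H](O[Al](C)C)/C(C)=C/[Al](C)C | intermediate
36 | (2E,4S)-4-hydroxy-3-methylpent-2-enoic acid | C[C@H](O)/C(C)=C/C(=O)O | intermediate
37 | acetic (2E,4S)-4-acetoxy-3-methylpent-2-enoic anhydride | CC(=O)O[C@@H](C)/C(C)=C/C(=O)OC(C)=O | intermediate
38 | (2E,4S)-4-acetoxy-3-methylpent-2-enoic acid | CC(=O)O[C@@H](C)/C(C)=C/C(=O)O | intermediate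
39 | (2E,4S)-4-acetoxy-3-methylpent-2-enoic 2,4,6-trichlorobenzoic anhydride | CC(=O)O[C@@H](C)/C(C)=C/C(=O)OC(=O)c1c(Cl)cc(Cl)cc1Cl | intermediate
40 | (1R,2R,3R,3aR,4S,6S,7aS)-3-[(1S)-1-acetoxyethyl]-6-{[(2E,4S)-4-acetoxy-3-methylpent-2-enoyl]oxy}-7-methylidene-4-[(2R)-2-methyloxiran-2-yl]-2-(2-methylpropanoyloxy)octahydro-1H-inden-1-yl (2R)-2-methylbutanoate (CNP0115861.1) | C=C1[C@H]2[C@@H](OC(=O)[C@H](C)CC)[C@H](OC(=O)C(C)C)[C@@H]([C@H](C)OC(C)=O)[C@@H]2[C@@H]([C@]2(C)CO2)C[C@@H]1OC(=O)/C=C(\C)[C@H](C)OC(C)=O | target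

**Step count and risks**

Total step count: 21. Longest linear sequence: 19 (steps 1–18 and 21); steps 19–20 form the side-chain branch.

Steps most likely to fail:

1. Step 14. The ruthenium vinylcarbene may be diverted by the tethered enone, and the hot, metal-containing medium may isomerise the dihydrofuran diene or erode the endo preference. Fallback: reverse the order of unmasking and ring formation so that the cycloaddition runs without metal. It sets out from 17. Me2BBr (CH2Cl2, −78 °C) removes the acetal to give the allylic alcohol F1, and the trichloroacetimidate/TfOH alkylation of step 13 gives the propargyl ether F2. Enyne metathesis (second-generation Grubbs catalyst, ethylene), now on a substrate without an electron-poor alkene, gives the silyl-protected diene F3. HF·pyridine gives the diene diol F4 and MnO2 gives the diene hydroxy enone F5. Acetylation (Ac2O, pyridine, DMAP) gives 24, which is heated in toluene without ruthenium and comes back to the route at 25.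

2. Step 15. The Lewis acid may ionise the allylic ether, with proton loss to a diene or capture of the cation at C6, and the silyl selenide may add to the ketone. Fallback: a two-stage opening through a halide. It sets out from 25: Me2BBr (CH2Cl2, −78 °C; then aq. NaHCO3) should cleave the primary allylic C–O bond to the bromo alcohol F6, and PhSeH/Et3N displaces the bromide by SN2 to come back at 27.

3. Step 17. Facial selection at the ketone may be poor if catalyst and substrate are mismatched, and the ylide or the lanthanum alkoxide may attack the ester groups. Fallback: build the oxirane last from an alkene with a chiral dioxirane. It sets out from 29: Ph3P=CH2 (THF, 0 °C) gives the isopropenyl selenide F7. H2O2/pyridine takes it through the isopropenyl selenoxide F8 and the isopropenyl selenenate F9 to the isopropenyl allylic alcohol F10. Yamaguchi esterification with 38 (through 39) gives the isopropenyl tetraester F11. Shi epoxidation (carbohydrate-derived chiral ketone of the N-aryl oxazolidinone type, Oxone (2KHSO5·KHSO4·K2SO4), K2CO3, MeCN/dimethoxymethane/H2O, 0 °C) of the only electron-rich, unhindered alkene comes back to the route at 40.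

Further compounds

F1 | step 14 | (3R,4R,5S,6E,8S)-8-[(tert-butyldimethylsilyl)oxy]-5-[(1S)-1-[(tert-butyldimethylsilyl)oxy]ethyl]-3-hydroxynona-1,6-dien-4-yl 2-methylpropanoate | C=C[C@@H](O)[C@H](OC(=O)C(C)C)[C@@H]([C@H](C)O[Si](C)(C)C(C)(C)C)/C=C/[C@H](C)O[Si](C)(C)C(C)(C)C
F2 | step 14 | (3R,4R,5S,6E,8S)-8-[(tert-butyldimethylsilyl)oxy]-5-[(1S)-1-[(tert-butyldimethylsilyl)oxy]ethyl]-3-(prop-2-yn-1-yloxy)nona-1,6-dien-4-yl 2-methylpropanoate | C=C[C@@H](OCC#C)[C@H](OC(=O)C(C)C)[C@@H]([C@H](C)O[Si](C)(C)C(C)(C)C)/C=C/[C@H](C)O[Si](C)(C)C(C)(C)C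
F3 | step 14 | (1R,2S,3E,5S)-5-[(tert-butyldimethylsilyl)oxy]-2-[(1S)-1-[(tert-butyldimethylsilyl)oxy]ethyl]-1-[(2R)-4-ethenyl-2,5-dihydrofuran-2-yl]hex-3-en-1-yl 2-methylpropanoate | C=CC1=C[C@H]([C@H](OC(=O)C(C)C)[C@@H]([C@H](C)O[Si](C)(C)C(C)(C)C)/C=C/[C@H](C)O[Si](C)(C)C(C)(C)C)OC1
F4 | step 14 | (1R,2R,3E,5S)-1-[(2R)-4-ethenyl-2,5-dihydrofuran-2-yl]-5-hydroxy-2-[(1S)-1-hydroxyethyl]hex-3-en-1-yl 2-methylpropanoate | C=CC1=C[C@H]([C@H](OC(=O)C(C)C)[C@@H]([C@H](C)O)/C=C/[C@H](C)O)OC1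
F5 | step 14 | (1R,2R,3E)-1-[(2R)-4-ethenyl-2,5-dihydrofuran-2-yl]-2-[(1S)-1-hydroxyethyl]-5-oxohex-3-en-1-yl 2-methylpropanoate | C=CC1=C[C@H]([C@H](OC(=O)C(C)C)[C@@H]([C@H](C)O)/C=C/C(C)=O)OC1
F6 | step 15 | (1R,2R,3R,3aR,4S,7aS)-4-acetyl-3-[(1S)-1-acetoxyethyl]-7-(bromomethyl)-1-hydroxy-2,3,3a,4,5,7a-hexahydro-1H-inden-2-yl 2-methylpropanoate | CC(=O)[C@H]1CC=C(CBr)[C@H]2[C@@H](O)[C@H](OC(=O)C(C)C)[C@@H]([C@H](C)OC(C)=O)[C@H]12
F7 | step 17 | (1R,2R,3R,3aR,4S,7aS)-3-[(1S)-1-acetoxyethyl]-2-(2-methylpropanoyloxy)-7-[(phenylselanyl)methyl]-4-(prop-1-en-2-yl)-2,3,3a,4,5,7a-hexahydro-1H-inden-1-yl (2R)-2-methylbutanoate | C=C(C)[C@H]1CC=C(C[Se]c3ccccc3)[C@H]2[C@@H](OC(=O)[C@H](C)CC)[C@H](OC(=O)C(C)C)[C@@H]([C@H](C)OC(C)=O)[C@H]12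
F8 | step 17 | Se-oxide (selenoxide) of F7 | C=C(C)[C@H]1CC=C(C[Se](=O)c3ccccc3)[C@H]2[C@@H](OC(=O)[C@H](C)CC)[C@H](OC(=O)C(C)C)[C@@H]([C@H](C)OC(C)=O)[C@H]12
F9 | step 17 | C6 O-phenylselanyl derivative (benzeneselenenate) of F10 | C=C1[C@H]2[C@@H](OC(=O)[C@H](C)CC)[C@H](OC(=O)C(C)C)[C@@H]([C@H](C)OC(C)=O)[C@@H]2[C@@H](C(C)=C)C[C@@H]1O[Se]c3ccccc3
F10 | step 17 | (1R,2R,3R,3aR,4S,6S,7aS)-3-[(1S)-1-acetoxyethyl]-6-hydroxy-7-methylidene-2-(2-methylpropanoyloxy)-4-(prop-1-en-2-yl)octahydro-1H-inden-1-yl (2R)-2-methylbutanoate | C=C1[C@H]2[C@@H](OC(=O)[C@H](C)CC)[C@H](OC(=O)C(C)C)[C@@H]([C@H](C)OC(C)=O)[C@@H]2[C@@H](C(C)=C)C[C@@H]1O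
F11 | step 17 | (1R,2R,3R,3aR,4S,6S,7aS)-3-[(1S)-1-acetoxyethyl]-6-{[(2E,4S)-4-acetoxy-3-methylpent-2-enoyl]oxy}-7-methylidene-2-(2-methylpropanoyloxy)-4-(prop-1-en-2-yl)octahydro-1H-inden-1-yl (2R)-2-methylbutanoate | C=C1[C@H]2[C@@H](OC(=O)[C@H](C)CC)[C@H](OC(=O)C(C)C)[C@@H]([C@H](C)OC(C)=O)[C@@H]2[C@@H](C(C)=C)C[C@@H]1OC(=O)/C=C(\C)[C@H](C)OC(C)=O
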